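**Plan**

1. Ring numbering as in the target: C1 = carbinol carbon bearing CH2OBz, C2 and C3 = acetoxy carbons, C4=C5 = alkene, C6 = allylic carbinol. The retrosynthesis cuts C4=C5 and C1–C2 together, which divides the carbocycle into two three-carbon halves: C2–C3–C4 (aldehyde 4) and C5–C6–C1 (bromodiene 10).
2. Enabling feature: in the cyclohexene the C4=C5 alkene lies directly opposite the C1–C2 bond and is flanked by the two allylic carbinols C3 and C6, so each half is a vinyl carbinol. C1, a carbinol with an extra CH2O arm, can be carried as a 2-metallated 1-alkene (later an exocyclic methylidene) that attacks the C2 aldehyde, while the two vinyl ends close by metathesis.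
3. Forward: fragment 1 (aldehyde 4, three steps) and fragment 2 (bromodiene 10, three steps) are joined and cyclised in one flask (step 7, the only ring-forming operation). This is two known reactions telescoped, not a single mechanistic event. The methylidene is then converted into C1(OH)CH2OBz by directed epoxidation and benzoate opening, followed by PMB removal, diacetylation and desilylation.
4. Stereochemistry: C3 from (S)-but-3-ene-1,2-diol; C6 from a Sharpless kinetic resolution; C2 by Cram-chelate 1,2-induction from C3; C1 by oxygen delivery from the C2 hydroxyl.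

Key step: step 7

**Route**

Step 1
Reactants: 1 (S)-but-3-ene-1,2-diol
Product: 2 (4S)-2-(4-methoxyphenyl)-4-vinyl-1,3-dioxolane (epimer mixture at the acetal carbon)
Conditions: 4-MeOC6H4CH(OMe)2, PPTS (cat.), CH2Cl2, rt
Reagents that add atoms: 4-methoxybenzaldehyde dimethyl acetal, COc1ccc(cc1)C(OC)OC
Why: Acid-catalysed transacetalisation of the 1,2-diol gives the five-membered 4-methoxybenzylidene acetal without touching the existing stereocentre (the new acetal carbon is an inconsequential epimer mixture).

Step 2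
Reactants: 2 (4S)-2-(4-methoxyphenyl)-4-vinyl-1,3-dioxolane
Product: 3 (2S)-2-[(4-methoxybenzyl)oxy]but-3-en-1-ol
Conditions: i-Bu2AlH, CH2Cl2, −78 to 0 °C; aqueous Rochelle salt
Reagents that add atoms: none
Why: In this regioselective reductive acetal opening aluminium should coordinate the less hindered primary oxygen, so hydride delivery leaves the PMB group on the secondary oxygen and frees the primary alcohol; no stereocentre is formed.

Step 3
Reactants: 3 (2S)-2-[(4-methoxybenzyl)oxy]but-3-en-1-ol
Product: 4 (2S)-2-[(4-methoxybenzyl)oxy]but-3-enal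
Conditions: Dess–Martin periodinane, NaHCO3, CH2Cl2, 0 °C; used at once
Reagents that add atoms: none
Why: Dess–Martin oxidation under buffered, non-basic conditions should give the α-alkoxy-β,γ-unsaturated aldehyde without epimerisation or migration of the double bond.

Step 4
Reactants: 5 bromoethene (vinyl bromide); 6 prop-2-enal (acrolein)
Product: 8 rac-2-bromopenta-1,4-dien-3-ol, via 1-bromo-1-lithioethene 7 (not isolated)
Conditions: LiN(i-Pr)2, THF/Et2O/pentane, −110 °C; then 6; AcOH quench
Reagents that add atoms: none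
Why: α-Lithiation of vinyl bromide at very low temperature gives the carbenoid 7, which should add 1,2 to acrolein (carbonyl addition) to give the racemic bis-allylic carbinol that is resolved in step 5.

Step 5
Reactants: 8 rac-2-bromopenta-1,4-dien-3-ol
Product: 9 (3S)-2-bromopenta-1,4-dien-3-ol
Conditions: Ti(OiPr)4 (cat.), L-(+)-diisopropyl tartrate, t-BuOOH (0.6 equiv), 4 Å molecular sieves, CH2Cl2, −20 °C, run to a little past half conversion
Reagents that add atoms: none
Why: In this Sharpless kinetic resolution the (R)-enantiomer should be epoxidised at its unsubstituted vinyl group and the (S)-alcohol, which becomes C6, recovered, while the electron-poor bromoalkene stays inert.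

Step 6
Reactants: 9 (3S)-2-bromopenta-1,4-dien-3-ol
Product: 10 (3S)-2-bromo-3-[(tert-butyldimethylsilyl)oxy]penta-1,4-diene
Conditions: TBSCl, imidazole, DMF, rt
Reagents that add atoms: tert-butyldimethylsilyl chloride, C[Si](C)(Cl)C(C)(C)C
Why: Silyl ether formation masks the allylic hydroxyl as a non-chelating group that survives the organometallic step and is removed last.

Step 7
Reactants: 10 (3S)-2-bromo-3-[(tert-butyldimethylsilyl)oxy]penta-1,4-diene; 4 (2S)-2-[(4-methoxybenzyl)oxy]but-3-enal
Product: 14 (1S,2S,5S)-5-[(tert-butyldimethylsilyl)oxy]-2-[(4-methoxybenzyl)oxy]-6-methylidenecyclohex-3-en-1-ol, via alkenyllithium 11 (not isolated), via alkenylmagnesium bromide 12 (not isolated), via triene alcohol 13 (not isolated)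
Conditions: t-BuLi (2 equiv), Et2O, −78 °C; MgBr2·OEt2; then 4, CH2Cl2, −78 °C; AcOH (1 equiv); second-generation Grubbs catalyst (5 mol %), CH2Cl2, 35–40 °C, same flask
Reagents that add atoms: none
Why: Bromine–lithium exchange and transmetalation give alkenylmagnesium 12, which adds to the aldehyde of 4 through a five-membered magnesium chelate between the carbonyl and PMB-ether oxygens (Cram chelate) to form C1–C2, and the resulting triene 13 then undergoes ring-closing metathesis of its two monosubstituted vinyl groups through ruthenacyclobutanes, with loss of ethene, to form C4=C5. The closest known reaction types are the chelation-controlled addition of alkenyl Grignard reagents to α-alkoxy aldehydes and the RCM of octa-1,7-dienes to cyclohexenes, here run in one flask. The only ring, the six-membered carbocycle, is closed by the metathesis (alkene-forming closure; the cis geometry of C4=C5 is enforced by the ring). The new stereocentre C2 is controlled by C3 of 4: in the chelate the nucleophile attacks the carbonyl face opposite the C3 vinyl group, giving the 2,3-syn alcohol, that is C2–O trans to C3–O in the ring, while C3 and C6 are carried unchanged. The step needs 1,2-addition without enolisation of the sensitive aldehyde (low temperature, Lewis-acidic magnesium) and site selectivity in the metathesis, which is secured because the 1,1-disubstituted methylidene could only close three- or four-membered rings.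

Step 8
Reactants: 14 (1S,2S,5S)-5-[(tert-butyldimethylsilyl)oxy]-2-[(4-methoxybenzyl)oxy]-6-methylidenecyclohex-3-en-1-ol
Product: 15 (3R,4R,5S,8S)-8-[(tert-butyldimethylsilyl)oxy]-5-[(4-methoxybenzyl)oxy]-1-oxaspiro[2.5]oct-6-en-4-ol
Conditions: VO(acac)2 (cat.), t-BuOOH, CH2Cl2, 0 °C to rt
Reagents that add atoms: tert-butyl hydroperoxide, CC(C)(C)OO
Why: In this hydroxyl-directed epoxidation the free C2 hydroxyl is allylic only to the exocyclic alkene and should deliver oxygen to its cis face, which sets the quaternary centre C1 with C1–O cis to C2–O.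

Step 9
Reactants: 15 (3R,4R,5S,8S)-8-[(tert-butyldimethylsilyl)oxy]-5-[(4-methoxybenzyl)oxy]-1-oxaspiro[2.5]oct-6-en-4-ol
Product: 16 [(1R,2R,3S,6S)-6-[(tert-butyldimethylsilyl)oxy]-1,2-dihydroxy-3-[(4-methoxybenzyl)oxy]cyclohex-4-en-1-yl]methyl benzoate
Conditions: PhCO2H, Ti(OiPr)4, CH2Cl2, rt
Reagents that add atoms: benzoic acid, OC(=O)c1ccccc1
Why: Titanium-assisted opening of the 2,3-epoxy alcohol by benzoate should occur by SN2 attack at the unsubstituted epoxide carbon, so the tertiary C1–O bond and its configuration are untouched.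

Step 10
Reactants: 16 [(1R,2R,3S,6S)-6-[(tert-butyldimethylsilyl)oxy]-1,2-dihydroxy-3-[(4-methoxybenzyl)oxy]cyclohex-4-en-1-yl]methyl benzoate
Product: 17 [(1R,2R,3S,6S)-6-[(tert-butyldimethylsilyl)oxy]-1,2,3-trihydroxycyclohex-4-en-1-yl]methyl benzoate
Conditions: DDQ, CH2Cl2/pH 7 buffer, 0 °C
Reagents that add atoms: none
Why: Oxidative cleavage of the PMB ether by DDQ (oxidation to the oxocarbenium ion, then hydrolysis) should free the C3 hydroxyl without affecting the benzoate, silyl ether or alkene.

Step 11
Reactants: 17 [(1R,2R,3S,6S)-6-[(tert-butyldimethylsilyl)oxy]-1,2,3-trihydroxycyclohex-4-en-1-yl]methyl benzoate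
Product: 18 [(1R,2R,3S,6S)-2,3-diacetoxy-6-[(tert-butyldimethylsilyl)oxy]-1-hydroxycyclohex-4-en-1-yl]methyl benzoate
Conditions: Ac2O, pyridine, DMAP (cat.), CH2Cl2, 0 °C
Reagents that add atoms: acetic anhydride, CC(=O)OC(C)=O
Why: DMAP-catalysed acylation should esterify the two secondary hydroxyls at C2 and C3, while the tertiary C1 hydroxyl is too hindered to react under these conditions.

Step 12
Reactants: 18 [(1R,2R,3S,6S)-2,3-diacetoxy-6-[(tert-butyldimethylsilyl)oxy]-1-hydroxycyclohex-4-en-1-yl]methyl benzoate
Product: 19 [(1S,2R,3S,6S)-2,3-diacetoxy-1,6-dihydroxycyclohex-4-en-1-yl]methyl benzoate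
Conditions: HF·pyridine, THF, 0 °C to rt
Reagents that add atoms: none
Why: Fluoride-mediated desilylation under mildly acidic conditions should free the C6 hydroxyl while avoiding the base-induced acyl migration that the neighbouring esters would otherwise risk.

**Compound list**

1 | (S)-but-3-ene-1,2-diol | C=C[C@H](O)CO | starting material
2 | (4S)-2-(4-methoxyphenyl)-4-vinyl-1,3-dioxolane | C=C[C@H]1COC(O1)c2ccc(OC)cc2 | intermediate
3 | (2S)-2-[(4-methoxybenzyl)oxy]but-3-en-1-ol | C=C[C@H](OCc1ccc(OC)cc1)CO | intermediate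
4 | (2S)-2-[(4-methoxybenzyl)oxy]but-3-enal | C=C[C@H](OCc1ccc(OC)cc1)C=O | intermediate
5 | bromoethene | C=CBr | starting material
6 | prop-2-enal | C=CC=O | starting material
7 | 1-bromo-1-lithioethene | [Li]C(Br)=C | intermediate
8 | rac-2-bromopenta-1,4-dien-3-ol | C=CC(O)C(Br)=C | intermediate
9 | (3S)-2-bromopenta-1,4-dien-3-ol | C=C(Br)[C@@H](O)C=C | intermediate
10 | (3S)-2-bromo-3-[(tert-butyldimethylsilyl)oxy]penta-1,4-diene | C=C(Br)[C@@H](O[Si](C)(C)C(C)(C)C)C=C | intermediate
11 | [(3S)-3-[(tert-butyldimethylsilyl)oxy]penta-1,4-dien-2-yl]lithium | C=C([Li])[C@@H](O[Si](C)(C)C(C)(C)C)C=C | intermediate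
12 | [(3S)-3-[(tert-butyldimethylsilyl)oxy]penta-1,4-dien-2-yl]magnesium bromide | C=C([Mg]Br)[C@@H](O[Si](C)(C)C(C)(C)C)C=C | intermediate
13 | (3S,4S,6S)-6-[(tert-butyldimethylsilyl)oxy]-3-[(4-methoxybenzyl)oxy]-5-methylideneocta-1,7-dien-4-ol | C=C[C@H](OCc1ccc(OC)cc1)[C@@H](O)C(=C)[C@@H](O[Si](C)(C)C(C)(C)C)C=C | intermediate
14 | (1S,2S,5S)-5-[(tert-butyldimethylsilyl)oxy]-2-[(4-methoxybenzyl)oxy]-6-methylidenecyclohex-3-en-1-ol | COc1ccc(CO[C@H]2C=C[C@H](O[Si](C)(C)C(C)(C)C)C(=C)[C@@H]2O)cc1 | intermediate
15 | (3R,4R,5S,8S)-8-[(tert-butyldimethylsilyl)oxy]-5-[(4-methoxybenzyl)oxy]-1-oxaspiro[2.5]oct-6-en-4-ol | COc1ccc(CO[C@H]2C=C[C@H](O[Si](C)(C)C(C)(C)C)[C@@]3(CO3)[C@@H]2O)cc1 | intermediate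
16 | [(1R,2R,3S,6S)-6-[(tert-butyldimethylsilyl)oxy]-1,2-dihydroxy-3-[(4-methoxybenzyl)oxy]cyclohex-4-en-1-yl]methyl benzoate | COc1ccc(CO[C@H]2C=C[C@H](O[Si](C)(C)C(C)(C)C)[C@@](O)(COC(=O)c3ccccc3)[C@@H]2O)cc1 | intermediate
17 | [(1R,2R,3S,6S)-6-[(tert-butyldimethylsilyl)oxy]-1,2,3-trihydroxycyclohex-4-en-1-yl]methyl benzoate | O[C@H]1C=C[C@H](O[Si](C)(C)C(C)(C)C)[C@@](O)(COC(=O)c2ccccc2)[C@@H]1O | intermediate
18 | [(1R,2R,3S,6S)-2,3-diacetoxy-6-[(tert-butyldimethylsilyl)oxy]-1-hydroxycyclohex-4-en-1-yl]methyl benzoate | CC(=O)O[C@H]1C=C[C@H](O[Si](C)(C)C(C)(C)C)[C@@](O)(COC(=O)c2ccccc2)[C@@H]1OC(C)=O | intermediate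
19 | [(1S,2R,3S,6S)-2,3-diacetoxy-1,6-dihydroxycyclohex-4-en-1-yl]methyl benzoate | CC(=O)O[C@H]1C=C[C@H](O)[C@@](O)(COC(=O)c2ccccc2)[C@@H]1OC(C)=O | target

**Summary**

Total steps: 12. Longest linear sequence: 9 steps (steps 1–3 then 7–12, or steps 4–6 then 7–12).

Steps most likely to fail:

Step 7. The chelate addition may lose facial control, the basic organometallic may isomerise 4 to the conjugated enal, the alkenyl-metal may undergo silyl migration or β-elimination, or the metathesis may stall in the salt-containing medium. The fallback sets out from 10 and 4 and comes back at 14. The union would be made under neutral Nozaki–Hiyama–Kishi conditions (CrCl2, NiCl2 cat., DMSO/THF) and the two bond formations uncoupled. This coupling is not chelation-controlled and is expected to favour the Felkin-type 2,3-anti triene alcohol (3S,4R,6S)-6-[(tert-butyldimethylsilyl)oxy]-3-[(4-methoxybenzyl)oxy]-5-methylideneocta-1,7-dien-4-ol F1. Isolated F1 would be cyclised with second-generation Grubbs catalyst in CH2Cl2 to the epimeric cyclohexenol (1R,2S,5S)-5-[(tert-butyldimethylsilyl)oxy]-2-[(4-methoxybenzyl)oxy]-6-methylidenecyclohex-3-en-1-ol F2. Its carbinol centre would be inverted by a Mitsunobu reaction (4-nitrobenzoic acid, PPh3, DIAD) to the ester (1S,2S,5S)-5-[(tert-butyldimethylsilyl)oxy]-2-[(4-methoxybenzyl)oxy]-6-methylidenecyclohex-3-en-1-yl 4-nitrobenzoate F3, and methanolysis (K2CO3, MeOH) would return 14.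

Step 8. Oxygen may be transferred to the wrong face of the methylidene, or the ring alkene may be epoxidised in competition. The fallback sets out from 14 and comes back at 16, bypassing 15. Hydrogen-bond-directed osmylation of 14 (OsO4·TMEDA, CH2Cl2, −78 °C, then aqueous Na2SO3) should add both oxygens cis to the free hydroxyl and give the triol (1R,2R,3S,6S)-6-[(tert-butyldimethylsilyl)oxy]-1-(hydroxymethyl)-3-[(4-methoxybenzyl)oxy]cyclohex-4-ene-1,2-diol F4. Selective benzoylation of its primary hydroxyl (BzCl, 2,4,6-collidine, CH2Cl2, −40 °C) would give 16.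

Step 5. The rate difference between the enantiomers may be too small, or the enantiomer to be recovered may be slowly epoxidised, since both alkenes of 8 are allylic to the same carbinol. The fallback sets out from 8 and comes back at 9. The racemate would instead be resolved by enzymatic transesterification (Candida antarctica lipase B, vinyl acetate, hexane, rt), in which the (R)-alcohol is expected to be acetylated and the (S)-alcohol 9 recovered by chromatography. No new compound lies on the way (F0).

**Further compounds**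

F1 | step 7 | (3S,4R,6S)-6-[(tert-butyldimethylsilyl)oxy]-3-[(4-methoxybenzyl)oxy]-5-methylideneocta-1,7-dien-4-ol | C=C[C@H](OCc1ccc(OC)cc1)[C@H](O)C(=C)[C@@H](O[Si](C)(C)C(C)(C)C)C=C
F2 | step 7 | (1R,2S,5S)-5-[(tert-butyldimethylsilyl)oxy]-2-[(4-methoxybenzyl)oxy]-6-methylidenecyclohex-3-en-1-ol | COc1ccc(CO[C@H]2C=C[C@H](O[Si](C)(C)C(C)(C)C)C(=C)[C@H]2O)cc1
F3 | step 7 | (1S,2S,5S)-5-[(tert-butyldimethylsilyl)oxy]-2-[(4-methoxybenzyl)oxy]-6-methylidenecyclohex-3-en-1-yl 4-nitrobenzoate | COc1ccc(CO[C@H]2C=C[C@H](O[Si](C)(C)C(C)(C)C)C(=C)[C@@H]2OC(=O)c3ccc(cc3)[N+](=O)[O-])cc1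
F4 | step 8 | (1R,2R,3S,6S)-6-[(tert-butyldimethylsilyl)oxy]-1-(hydroxymethyl)-3-[(4-methoxybenzyl)oxy]cyclohex-4-ene-1,2-diol | COc1ccc(CO[C@H]2C=C[C@H](O[Si](C)(C)C(C)(C)C)[C@@](O)(CO)[C@@H]2O)cc1
F0 | step 5 | none | none
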